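The ten-membered ring is traced back to the six-membered ring of carvone. Its C6 oxygen, flanked by the Z C4=C5 alkene and, across C7–C9, by the E C1=C10 alkene that later bears the epoxide, is the cyclodec-5-enone pattern of a 1,2-dialkenylcyclohexenol. One alkoxide-accelerated [3,3] shift forms C8–C9, cuts C6–C1, expands the ring by four atoms, fixes both alkene geometries and sets C8 as a C–Si bond. The precursor is trans-1-[(E)-2-(benzyldimethylsilyl)vinyl]-6-isopropenylcyclohex-2-enol 12 with the C3 oxygen in place. After C–Si oxidation, the C8 hydroxyl steers C7 alkylation and C6 reduction; lactonisation, methylenation, two acylations and epoxidation finish.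

Key step: step 7

Remarks on the chemistry
- Locants C1–C15 are the germacrane locants of the target and are used for every ten-membered compound: C6 lactone carbinol, C7 ring-fusion carbon, C8 ester carbinol, C11–C13 lactone arm, C14 on C10, C15 on C4; 2' and 3' are the oxirane carbons of the C8 acyl group.
- The C3 oxygen is carried as a triisopropylsilyl ether so that it outlasts the fluoride that unmasks C8.
- In the enolate that leaves the rearrangement, the ring covers one face of C7 and the C8–Si bond lies in the enolate plane, so direct alkylation there is expected to give the C7 epimer; the C–Si bond is therefore oxidised first and C7 is alkylated through the chelated dianion of the ketol.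

Step 1
Reactants: 1 (R)-carvone
Product: 2 (1R,5R)-cis-carveol
Conditions: NaBH4, CeCl3·7H2O, MeOH, 0 °C
Reagents that add atoms: none
Why: Luche 1,2-reduction of the enone, in which hydride adds axially to the half-chair that carries the isopropenyl group equatorially and so gives the equatorial alcohol cis to that group (new C1 centre R).

Step 2
Reactants: 2 (1R,5R)-cis-carveol
Product: 4 (1S,5R)-trans-carveol, via trans-carveyl 4-nitrobenzoate 3 (not isolated)
Conditions: PPh3, DIAD, 4-nitrobenzoic acid, THF, 0 °C to rt; then K2CO3 (cat.), MeOH, rt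
Reagents that add atoms: 4-nitrobenzoic acid, OC(=O)c1ccc(cc1)[N+](=O)[O-] (supplies the new C1 oxygen)
Why: Mitsunobu esterification inverts the allylic carbinol by SN2 displacement of the oxyphosphonium group, and methanolysis of the ester frees the trans alcohol (C1 now S).

Step 3
Reactants: 4 (1S,5R)-trans-carveol
Product: 5 (1S,5R)-trans-carveyl triisopropylsilyl ether
Conditions: TIPSOTf, 2,6-lutidine, CH2Cl2, −78 to 0 °C
Reagents that add atoms: triisopropylsilyl triflate, CC(C)[Si](OS(=O)(=O)C(F)(F)F)(C(C)C)C(C)C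
Why: routine O-silylation of a secondary alcohol that touches no stereocentre and installs an ether stable to chromium oxidants, organometallics, KH and brief cold fluoride.

Step 4
Reactants: 5 (1S,5R)-trans-carveyl triisopropylsilyl ether
Product: 6 (4S,6R)-3-methyl-6-(prop-1-en-2-yl)-4-(triisopropylsilyloxy)cyclohex-2-en-1-one
Conditions: CrO3, 3,5-dimethylpyrazole, CH2Cl2, −20 °C
Reagents that add atoms: chromium trioxide, O=[Cr](=O)=O
Why: allylic oxidation of a 1-methylcyclohexene with the CrO3–dimethylpyrazole complex should convert the only allylic ring methylene into the β-methyl enone, the C–H under the bulky silyl ether and the isopropenyl positions being less reactive and the non-basic medium leaving the stereocentre next to the new ketone unenolised.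

Step 5
Reactants: 7 (E)-1,2-bis(tributylstannyl)ethene; 8 benzylchlorodimethylsilane
Product: 10 (E)-benzyldimethyl[2-(tributylstannyl)ethenyl]silane, via stannylvinyllithium 9 (not isolated)
Conditions: n-BuLi (1 equiv), THF, −78 °C; then 8, −78 to 0 °C
Reagents that add atoms: none
Why: tin–lithium exchange of one stannyl group proceeds with retention of the E geometry, and the vinyllithium is silylated at carbon by the chlorosilane.

Step 6
Reactants: 6 (4S,6R)-3-methyl-6-(prop-1-en-2-yl)-4-(triisopropylsilyloxy)cyclohex-2-en-1-one; 10 (E)-benzyldimethyl[2-(tributylstannyl)ethenyl]silane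
Product: 12 (1R,4S,6R)-1-[(E)-2-(benzyldimethylsilyl)ethenyl]-3-methyl-6-(prop-1-en-2-yl)-4-(triisopropylsilyloxy)cyclohex-2-en-1-ol, via silylvinyllithium 11 (not isolated)
Conditions: 10, n-BuLi, THF, −78 °C; CeCl3, −78 °C; then 6, −78 °C; aq NH4Cl
Reagents that add atoms: none
Why: tin–lithium exchange, transmetalation to the weakly basic organocerium (which suppresses enolisation of the doubly activated α'-hydrogen) and 1,2-addition to the enone, the nucleophile entering equatorially on the face opposite the neighbouring pseudoequatorial isopropenyl group so that the two alkenyl arms end up trans (new carbinol centre R).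

Step 7
Reactants: 12 (1R,4S,6R)-1-[(E)-2-(benzyldimethylsilyl)ethenyl]-3-methyl-6-(prop-1-en-2-yl)-4-(triisopropylsilyloxy)cyclohex-2-en-1-ol
Product: 14 (3S,8R)-8-(benzyldimethylsilyl)-4,10-dimethyl-3-(triisopropylsilyloxy)cyclodeca-1(10)E,4Z-dien-6-one, via potassium enolate 13 (not isolated)
Conditions: KH, 18-crown-6, THF, 0 °C to rt; then AcOH, THF, −78 °C
Reagents that add atoms: none
Why: KH with 18-crown-6 gives the bare potassium alkoxide, whose 1,5-diene C8=C7–C6–C1–C10=C9 undergoes a charge-accelerated [3,3] shift that forms C8–C9 and cleaves C6–C1, leaving the C6 enolate 13, which cold acetic acid protonates at C7. The closest known reaction type is the anionic oxy-Cope rearrangement of trans-1,2-dialkenylcyclohexanols and 1-vinyl-6-alkenylcyclohex-2-enols to cyclodec-5-enones. The ten-membered ring is not closed end to end but arises by four-atom ring expansion, the new σ bond joining the two alkenyl termini while the ring bond between their anchoring carbons is cut. The only new stereocentre, C8, is fixed by the chair transition state in which both arms are equatorial on the cyclohexene and the E vinylsilane places silicon equatorial, so the configuration of the carbinol carbon and of the isopropenyl-bearing carbon is relayed to C8 (R, silicon where the oxygen will be) and to the E geometry of C1=C10, while the cis ring alkene becomes Z C4=C5. The step needs the chair [3,3] pathway rather than a boat, a [1,3] shift or fragmentation, which the trans-diequatorial arms and the ion-pair-free alkoxide secure; the E geometry keeps silicon out of reach of the alkoxide and carbon-bound silicon at C8 cannot be expelled from the enolate.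

Step 8
Reactants: 14 (3S,8R)-8-(benzyldimethylsilyl)-4,10-dimethyl-3-(triisopropylsilyloxy)cyclodeca-1(10)E,4Z-dien-6-one
Product: 16 (3S,8R)-8-hydroxy-4,10-dimethyl-3-(triisopropylsilyloxy)cyclodeca-1(10)E,4Z-dien-6-one, via fluorosilane 15 (not isolated)
Conditions: TBAF, THF, 0 °C, 15 min; then KHCO3, 30% H2O2, MeOH/THF, rt
Reagents that add atoms: hydrogen peroxide, OO; tetrabutylammonium fluoride, [F-].CCCC[N+](CCCC)(CCCC)CCCC (fluorine in 15 only)
Why: Tamao–Fleming oxidation of the benzyldimethylsilyl group, in which fluoride cleaves the benzyl–silicon bond and peroxide then induces the 1,2-shift of C8 from silicon to oxygen with retention, so the C8 hydroxyl keeps the configuration set in step 7 while the hindered C3 silyl ether should survive the short cold fluoride exposure.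

Step 9
Reactants: 16 (3S,8R)-8-hydroxy-4,10-dimethyl-3-(triisopropylsilyloxy)cyclodeca-1(10)E,4Z-dien-6-one
Product: 18 methyl 2-[(3S,7R,8R)-8-hydroxy-4,10-dimethyl-6-oxo-3-(triisopropylsilyloxy)cyclodeca-1(10)E,4Z-dien-7-yl]acetate, via dilithium dianion 17 (not isolated)
Conditions: LDA (2.3 equiv), THF, −78 to −40 °C; methyl bromoacetate, DMPU, −78 °C; AcOH, −78 °C
Reagents that add atoms: methyl bromoacetate, COC(=O)CBr
Why: Fráter–Seebach-type alkylation of the aldolate dianion, in which lithium bridging O6 and O8 holds the C8 oxygen in the enolate plane with the C8–C9 ring bond over one face, so the bromoacetate should enter C7 on the open face anti to C9 and give the 7,8-anti product (C7 R).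

Step 10
Reactants: 18 methyl 2-[(3S,7R,8R)-8-hydroxy-4,10-dimethyl-6-oxo-3-(triisopropylsilyloxy)cyclodeca-1(10)E,4Z-dien-7-yl]acetate
Product: 20 (3S,6R,7R,8R)-8-hydroxy-3-(triisopropylsilyloxy)-13-norgermacra-1(10)E,4Z-dien-12,6-olide, via diol ester 19 (not isolated)
Conditions: Me4NBH(OAc)3, MeCN/AcOH, −30 °C; then PPTS (cat.), CH2Cl2, rt to 40 °C
Reagents that add atoms: none
Why: Evans–Saksena reduction, in which boron bound to O8 delivers hydride to the C6 carbonyl through a chair-like six-membered transition state to give the 1,3-anti diol (C6 R), after which the C6 hydroxyl, syn to the C7 acetate arm, is expected to close the trans-fused γ-lactone in preference to O8.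

Step 11
Reactants: 20 (3S,6R,7R,8R)-8-hydroxy-3-(triisopropylsilyloxy)-13-norgermacra-1(10)E,4Z-dien-12,6-olide
Product: 23 (3S,6R,7R,8R)-8-hydroxy-3-(triisopropylsilyloxy)germacra-1(10)E,4Z,11(13)-trien-12,6-olide, via Mannich base 21 (not isolated), via trimethylammonium iodide 22 (not isolated)
Conditions: LDA (2.5 equiv), THF, −78 °C; Me2N=CH2 I, −78 to 0 °C; then MeI, MeOH, rt; then aq NaHCO3, EtOAc, rt
Reagents that add atoms: Eschenmoser's salt, C=[N+](C)C.[I-]; iodomethane, CI (methyl in 22 only)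
Why: Eschenmoser methylenation, in which the lactone enolate formed beside the C8 lithium alkoxide is aminomethylated at C11 and quaternisation followed by mild base eliminates trimethylamine to the exocyclic methylene, erasing the transient C11 centre.

Step 12
Reactants: 24 angelic acid
Product: 25 (Z)-2-methylbut-2-en-1-ol
Conditions: LiAlH4, Et2O, 0 °C
Reagents that add atoms: none
Why: hydride reduction of the carboxylic acid to the allylic alcohol, which should leave the Z alkene untouched and unisomerised.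

Step 13
Reactants: 25 (Z)-2-methylbut-2-en-1-ol
Product: 26 [(2R,3S)-2,3-dimethyloxiran-2-yl]methanol
Conditions: Ti(OiPr)4 (cat.), D-(−)-diethyl tartrate (cat.), t-BuOOH, 4 Å MS, CH2Cl2, −20 °C
Reagents that add atoms: tert-butyl hydroperoxide, CC(C)(C)OO
Why: Sharpless asymmetric epoxidation of the allylic alcohol, the unnatural tartrate directing oxygen to the alkene face that gives the 2R,3S epoxide with the Z geometry retained as the cis relation of hydroxymethyl and the C3 methyl.

Step 14
Reactants: 26 [(2R,3S)-2,3-dimethyloxiran-2-yl]methanol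
Product: 27 (2S,3S)-2,3-dimethyloxirane-2-carboxylic acid
Conditions: RuCl3 (cat.), NaIO4, CCl4/MeCN/H2O, rt
Reagents that add atoms: water, O
Why: RuO4-catalysed oxidation of the primary epoxy alcohol to the glycidic acid leaves both ring centres untouched, the C2 descriptor changing only because the carboxyl group gains priority.

Step 15
Reactants: 23 (3S,6R,7R,8R)-8-hydroxy-3-(triisopropylsilyloxy)germacra-1(10)E,4Z,11(13)-trien-12,6-olide; 27 (2S,3S)-2,3-dimethyloxirane-2-carboxylic acid
Product: 29 (3S,6R,7R,8R)-8-[(2S,3S)-2,3-dimethyloxirane-2-carbonyloxy]-3-(triisopropylsilyloxy)germacra-1(10)E,4Z,11(13)-trien-12,6-olide, via mixed anhydride 28 (not isolated)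
Conditions: 27, 2,4,6-trichlorobenzoyl chloride, Et3N, THF, rt; then 23, DMAP, toluene, rt to 40 °C
Reagents that add atoms: 2,4,6-trichlorobenzoyl chloride, ClC(=O)c1c(Cl)cc(Cl)cc1Cl (aroyl group in 28 only)
Why: Yamaguchi esterification of the hindered C8 alcohol by acyl–oxygen bond formation, which leaves C8 and the non-enolisable quaternary C2' unchanged.

Step 16
Reactants: 29 (3S,6R,7R,8R)-8-[(2S,3S)-2,3-dimethyloxirane-2-carbonyloxy]-3-(triisopropylsilyloxy)germacra-1(10)E,4Z,11(13)-trien-12,6-olide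
Product: 30 (3S,6R,7R,8R)-8-[(2S,3S)-2,3-dimethyloxirane-2-carbonyloxy]-3-hydroxygermacra-1(10)E,4Z,11(13)-trien-12,6-olide
Conditions: HF·pyridine, pyridine, THF, 0 °C to rt
Reagents that add atoms: none
Why: buffered fluoride cleavage of the silyl ether, conditions that should spare the ester, the glycidate epoxide and the α-methylene lactone.

Step 17
Reactants: 30 (3S,6R,7R,8R)-8-[(2S,3S)-2,3-dimethyloxirane-2-carbonyloxy]-3-hydroxygermacra-1(10)E,4Z,11(13)-trien-12,6-olide
Product: 31 (3S,6R,7R,8R)-8-[(2S,3S)-2,3-dimethyloxirane-2-carbonyloxy]-3-(3-methylbutanoyloxy)germacra-1(10)E,4Z,11(13)-trien-12,6-olide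
Conditions: 3-methylbutanoyl chloride, pyridine, DMAP (cat.), CH2Cl2, 0 °C
Reagents that add atoms: 3-methylbutanoyl chloride, CC(C)CC(Cl)=O
Why: O-acylation of the only free hydroxyl, the allylic C3 alcohol, with retention at C3.

Step 18
Reactants: 31 (3S,6R,7R,8R)-8-[(2S,3S)-2,3-dimethyloxirane-2-carbonyloxy]-3-(3-methylbutanoyloxy)germacra-1(10)E,4Z,11(13)-trien-12,6-olide
Product: 32 CNP0167461.1
Conditions: mCPBA, NaHCO3, CH2Cl2, 0 °C
Reagents that add atoms: 3-chloroperoxybenzoic acid, OOC(=O)c1cccc(Cl)c1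
Why: Prilezhaev epoxidation of the most electron-rich alkene, C1=C10 (C4=C5 is deactivated by two allylic acyloxy groups and the methylene lactone is electron-poor), stereospecific for the E geometry and expected to occur on the outward face of that alkene to give the 1R,10R trans epoxide.

Compound list
1 | (R)-carvone | CC1=CC[C@H](CC1=O)C(=C)C | starting material
2 | (1R,5R)-cis-carveol | CC1=CC[C@H](C[C@H]1O)C(=C)C | intermediate
3 | (1S,5R)-trans-carveyl 4-nitrobenzoate | CC1=CC[C@H](C[C@@H]1OC(=O)c2ccc(cc2)[N+](=O)[O-])C(=C)C | intermediate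
4 | (1S,5R)-trans-carveol | CC1=CC[C@H](C[C@@H]1O)C(=C)C | intermediate
5 | (1S,5R)-trans-carveyl triisopropylsilyl ether | CC1=CC[C@H](C[C@@H]1O[Si](C(C)C)(C(C)C)C(C)C)C(=C)C | intermediate
6 | (4S,6R)-3-methyl-6-(prop-1-en-2-yl)-4-(triisopropylsilyloxy)cyclohex-2-en-1-one | CC1=CC(=O)[C@H](C[C@@H]1O[Si](C(C)C)(C(C)C)C(C)C)C(=C)C | intermediate
7 | (E)-1,2-bis(tributylstannyl)ethene | CCCC[Sn](CCCC)(CCCC)/C=C/[Sn](CCCC)(CCCC)CCCC | starting material
8 | benzylchlorodimethylsilane | C[Si](C)(Cl)Cc1ccccc1 | starting material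
9 | (E)-2-(tributylstannyl)vinyllithium | [Li]/C=C/[Sn](CCCC)(CCCC)CCCC | intermediate
10 | (E)-benzyldimethyl[2-(tributylstannyl)ethenyl]silane | C[Si](C)(Cc1ccccc1)/C=C/[Sn](CCCC)(CCCC)CCCC | intermediate
11 | (E)-2-(benzyldimethylsilyl)vinyllithium | [Li]/C=C/[Si](C)(C)Cc1ccccc1 | intermediate
12 | (1R,4S,6R)-1-[(E)-2-(benzyldimethylsilyl)ethenyl]-3-methyl-6-(prop-1-en-2-yl)-4-(triisopropylsilyloxy)cyclohex-2-en-1-ol | O[C@]1(/C=C/[Si](C)(C)Cc2ccccc2)C=C(C)[C@@H](O[Si](C(C)C)(C(C)C)C(C)C)C[C@@H]1C(C)=C | intermediate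
13 | potassium (3S,8R)-8-(benzyldimethylsilyl)-4,10-dimethyl-3-(triisopropylsilyloxy)cyclodeca-1(10)E,4Z,6-trien-6-olate (enolate oxygen cis to C8) | [K+].[O-]/C1=C\[C@H]([Si](C)(C)Cc2ccccc2)C/C(C)=C/C[C@H](O[Si](C(C)C)(C(C)C)C(C)C)/C(C)=C\1 | intermediate
14 | (3S,8R)-8-(benzyldimethylsilyl)-4,10-dimethyl-3-(triisopropylsilyloxy)cyclodeca-1(10)E,4Z-dien-6-one | O=C1/C=C(/C)[C@@H](O[Si](C(C)C)(C(C)C)C(C)C)C/C=C(\C)/C[C@@H]([Si](C)(C)Cc2ccccc2)C1 | intermediate
15 | (3S,8R)-8-(fluorodimethylsilyl)-4,10-dimethyl-3-(triisopropylsilyloxy)cyclodeca-1(10)E,4Z-dien-6-one | O=C1/C=C(/C)[C@@H](O[Si](C(C)C)(C(C)C)C(C)C)C/C=C(\C)/C[C@@H]([Si](C)(C)F)C1 | intermediate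
16 | (3S,8R)-8-hydroxy-4,10-dimethyl-3-(triisopropylsilyloxy)cyclodeca-1(10)E,4Z-dien-6-one | O=C1/C=C(/C)[C@@H](O[Si](C(C)C)(C(C)C)C(C)C)C/C=C(\C)/C[C@@H](O)C1 | intermediate
17 | dilithium salt of 16 (C6 enolate with oxygen cis to C8, C8 alkoxide; 3S,8R) | [Li+].[Li+].[O-]/C1=C\[C@H]([O-])C/C(C)=C/C[C@H](O[Si](C(C)C)(C(C)C)C(C)C)/C(C)=C\1 | intermediate
18 | methyl 2-[(3S,7R,8R)-8-hydroxy-4,10-dimethyl-6-oxo-3-(triisopropylsilyloxy)cyclodeca-1(10)E,4Z-dien-7-yl]acetate | O=C1/C=C(/C)[C@@H](O[Si](C(C)C)(C(C)C)C(C)C)C/C=C(\C)/C[C@@H](O)[C@H]1CC(=O)OC | intermediate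
19 | methyl 2-[(3S,6R,7R,8R)-6,8-dihydroxy-4,10-dimethyl-3-(triisopropylsilyloxy)cyclodeca-1(10)E,4Z-dien-7-yl]acetate | O[C@@H]1/C=C(/C)[C@@H](O[Si](C(C)C)(C(C)C)C(C)C)C/C=C(\C)/C[C@@H](O)[C@H]1CC(=O)OC | intermediate
20 | (3S,6R,7R,8R)-8-hydroxy-3-(triisopropylsilyloxy)-13-norgermacra-1(10)E,4Z-dien-12,6-olide | C1C(=O)O[C@@H]2/C=C(/C)[C@@H](O[Si](C(C)C)(C(C)C)C(C)C)C/C=C(\C)/C[C@@H](O)[C@@H]12 | intermediate
21 | (3S,6R,7R,8R)-13-(dimethylamino)-8-hydroxy-3-(triisopropylsilyloxy)germacra-1(10)E,4Z-dien-12,6-olide (C11 epimers) | CN(C)CC1C(=O)O[C@@H]2/C=C(/C)[C@@H](O[Si](C(C)C)(C(C)C)C(C)C)C/C=C(\C)/C[C@@H](O)[C@@H]12 | intermediate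
22 | N-methyl quaternary iodide of 21 (13-trimethylammonio, C11 epimers) | C[N+](C)(C)CC1C(=O)O[C@@H]2/C=C(/C)[C@@H](O[Si](C(C)C)(C(C)C)C(C)C)C/C=C(\C)/C[C@@H](O)[C@@H]12.[I-] | intermediate
23 | (3S,6R,7R,8R)-8-hydroxy-3-(triisopropylsilyloxy)germacra-1(10)E,4Z,11(13)-trien-12,6-olide | C=C1C(=O)O[C@@H]2/C=C(/C)[C@@H](O[Si](C(C)C)(C(C)C)C(C)C)C/C=C(\C)/C[C@@H](O)[C@@H]12 | intermediate
24 | angelic acid, (Z)-2-methylbut-2-enoic acid | C/C=C(/C)C(=O)O | starting material
25 | (Z)-2-methylbut-2-en-1-ol | C/C=C(/C)CO | intermediate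
26 | [(2R,3S)-2,3-dimethyloxiran-2-yl]methanol | OC[C@@]1(C)O[C@H]1C | intermediate
27 | (2S,3S)-2,3-dimethyloxirane-2-carboxylic acid | OC(=O)[C@@]1(C)O[C@H]1C | intermediate
28 | (2S,3S)-2,3-dimethyloxirane-2-carboxylic 2,4,6-trichlorobenzoic anhydride | O=C(OC(=O)c1c(Cl)cc(Cl)cc1Cl)[C@@]2(C)O[C@H]2C | intermediate
29 | (3S,6R,7R,8R)-8-[(2S,3S)-2,3-dimethyloxirane-2-carbonyloxy]-3-(triisopropylsilyloxy)germacra-1(10)E,4Z,11(13)-trien-12,6-olide | C=C1C(=O)O[C@@H]2/C=C(/C)[C@@H](O[Si](C(C)C)(C(C)C)C(C)C)C/C=C(\C)/C[C@@H](OC(=O)[C@@]3(C)O[C@H]3C)[C@@H]12 | intermediate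
30 | (3S,6R,7R,8R)-8-[(2S,3S)-2,3-dimethyloxirane-2-carbonyloxy]-3-hydroxygermacra-1(10)E,4Z,11(13)-trien-12,6-olide | C=C1C(=O)O[C@@H]2/C=C(/C)[C@@H](O)C/C=C(\C)/C[C@@H](OC(=O)[C@@]3(C)O[C@H]3C)[C@@H]12 | intermediate
31 | (3S,6R,7R,8R)-8-[(2S,3S)-2,3-dimethyloxirane-2-carbonyloxy]-3-(3-methylbutanoyloxy)germacra-1(10)E,4Z,11(13)-trien-12,6-olide | C=C1C(=O)O[C@@H]2/C=C(/C)[C@@H](OC(=O)CC(C)C)C/C=C(\C)/C[C@@H](OC(=O)[C@@]3(C)O[C@H]3C)[C@@H]12 | intermediate
32 | CNP0167461.1, (1R,3S,6R,7R,8R,10R)-1,10-epoxy-8-[(2S,3S)-2,3-dimethyloxirane-2-carbonyloxy]-3-(3-methylbutanoyloxy)germacra-4Z,11(13)-dien-12,6-olide | C=C1C(=O)O[C@@H]2/C=C(/C)[C@@H](OC(=O)CC(C)C)C[C@H]3O[C@]3(C)C[C@@H](OC(=O)[C@@]3(C)O[C@H]3C)[C@@H]12 | target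

Total step count: 18. Longest linear sequence: 14 steps (steps 1–4, 6–11, 15–18).

Steps most likely to fail

Step 7 (key step). The doubly allylic potassium alkoxide may fragment by loss of the silylvinyl anion or follow a [1,3] shift, and any cis-dialkenyl contaminant from step 6 would react through a boat and erode the C8 configuration and the C1=C10 geometry. The fallback sets out from 12 and returns at 14. It abandons charge acceleration and runs the sigmatropic shift on the neutral alcohol thermally (degassed N-methylpyrrolidone, sealed tube, about 200 °C, or flash vacuum pyrolysis). This thermal oxy-Cope rearrangement passes through the enol F1, which tautomerises to ketone 14, so neither an alkoxide nor an enolate is involved.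

Step 9. The lithium aldolate may open by retro-aldol cleavage or dehydrate before the second deprotonation, or facial control at C7 may be incomplete. The fallback sets out from 14 and returns at 18. It attaches the C7 arm before the silicon is oxidised and creates the C7 centre by protonation instead of alkylation. Aldol addition of the lithium enolate of 14 (LiN(SiMe3)2, THF, −78 °C) to methyl glyoxylate gives aldol adduct F2, and mesylation–elimination (MsCl, Et3N) gives alkylidene keto ester F3. Conjugate hydride addition at C11 (LiBH(s-Bu)3, THF, −78 °C), followed by kinetic protonation of the resulting C6 enolate on its open face (t-BuOH, −78 °C), gives silyl keto ester F4. Tamao–Fleming oxidation as in step 8 then returns 18.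

Step 10. The C7 ester arm may close onto O8 instead of O6, since both hydroxyls are γ to the ester, or the two lactones may equilibrate. The fallback sets out from 18 and returns at 20. It differentiates the two oxygens during the reduction by an Evans–Tishchenko reaction (SmI2 catalyst, acetaldehyde, THF, −10 °C). This delivers hydride from the C8 hemiacetal to C6 with the same 1,3-anti sense and leaves C8 as its acetate in hydroxy acetate F5. Only O6 can then lactonise (PPTS) to acetoxy lactone F6, and brief methanolysis (K2CO3, MeOH, 0 °C) frees the C8 hydroxyl to give 20.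

Further compounds
F1 | step 7 | enol tautomer of 14, (3S,8R)-8-(benzyldimethylsilyl)-4,10-dimethyl-3-(triisopropylsilyloxy)cyclodeca-1(10)E,4Z,6-trien-6-ol (hydroxyl cis to C8) | O/C1=C\[C@H]([Si](C)(C)Cc2ccccc2)C/C(C)=C/C[C@H](O[Si](C(C)C)(C(C)C)C(C)C)/C(C)=C\1
F2 | step 9 | methyl 2-hydroxy-2-[(3S,8R)-8-(benzyldimethylsilyl)-4,10-dimethyl-6-oxo-3-(triisopropylsilyloxy)cyclodeca-1(10)E,4Z-dien-7-yl]acetate (C7 and C11 epimers) | O=C1/C=C(/C)[C@@H](O[Si](C(C)C)(C(C)C)C(C)C)C/C=C(\C)/C[C@@H]([Si](C)(C)Cc2ccccc2)C1C(O)C(=O)OC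
F3 | step 9 | methyl 2-[(3S,8R)-8-(benzyldimethylsilyl)-4,10-dimethyl-6-oxo-3-(triisopropylsilyloxy)cyclodeca-1(10)E,4Z-dien-7-ylidene]acetate (ester cis to C8) | COC(=O)/C=C1/C(=O)/C=C(/C)[C@@H](O[Si](C(C)C)(C(C)C)C(C)C)C/C=C(\C)/C[C@H]1[Si](C)(C)Cc2ccccc2
F4 | step 9 | methyl 2-[(3S,7S,8R)-8-(benzyldimethylsilyl)-4,10-dimethyl-6-oxo-3-(triisopropylsilyloxy)cyclodeca-1(10)E,4Z-dien-7-yl]acetate (C7 arranged as in 18; descriptor S because silicon outranks oxygen) | O=C1/C=C(/C)[C@@H](O[Si](C(C)C)(C(C)C)C(C)C)C/C=C(\C)/C[C@@H]([Si](C)(C)Cc2ccccc2)[C@H]1CC(=O)OC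
F5 | step 10 | methyl 2-[(3S,6R,7S,8R)-8-acetoxy-6-hydroxy-4,10-dimethyl-3-(triisopropylsilyloxy)cyclodeca-1(10)E,4Z-dien-7-yl]acetate (arranged as 19; C7 descriptor changes with the priorities) | O[C@@H]1/C=C(/C)[C@@H](O[Si](C(C)C)(C(C)C)C(C)C)C/C=C(\C)/C[C@@H](OC(C)=O)[C@H]1CC(=O)OC
F6 | step 10 | (3S,6R,7R,8R)-8-acetoxy-3-(triisopropylsilyloxy)-13-norgermacra-1(10)E,4Z-dien-12,6-olide | C1C(=O)O[C@@H]2/C=C(/C)[C@@H](O[Si](C(C)C)(C(C)C)C(C)C)C/C=C(\C)/C[C@@H](OC(C)=O)[C@@H]12
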